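**Plan**

- Retrosynthesis: the C–N bond of the aminoquinone is cut back to a methoxyquinone, the quinone to a 2,3,5,6-tetramethoxyphenyl ring, and the 9-methyl group to a carboxyl group.
- Enabling feature: in ring B the bond C9–C10 lies next to the C5=C6 double bond, and quaternary C9 carries a one-carbon branch that can be a reduced carboxyl. Ring B is therefore a γ,δ-unsaturated acid in disguise, and C9–C10 is cut by a retro-[3,3] shift to a δ-lactone whose carbinol carbon C6 bears the 6,6-dimethylcyclohexenyl group (ring A).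
- Further cuts: C9–CH2Ar (enolate alkylation), C8–CH3 (cuprate addition), the lactone C=C (metathesis), the ester C–O, and C6–C7 (allylboration of the ring A aldehyde).
- Forward order: ring A is bought as 2,2-dimethylcyclohexanone, the lactone ring is closed by metathesis, ring B arises in the Claisen ring contraction, and the quinone is unveiled last.
- Stereochemistry: C6 is set by reagent-controlled allylboration, the C8 methyl by trans-selective conjugate addition relative to C6, and C9 and C10 by transfer from C6 through the boat transition state.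

Key step: step 10

Remark: the decalin carbons carry the usual sesquiterpenoid numbers (C1–C10); lactone 16 is drawn as the expected 3,4-trans epimer, its C3 epimer being equally usable because C3 becomes planar in step 10; salts that are merely protonated on aqueous work-up carry no number.

**Route**

Step 1
Reactants: 1 2,2-dimethylcyclohexanone
Product: 2 N'-(2,2-dimethylcyclohexylidene)-2,4,6-triisopropylbenzenesulfonohydrazide
Conditions: 2,4,6-(iPr)3C6H2SO2NHNH2, conc. HCl (cat.), MeOH, rt
Reagents that add atoms: 2,4,6-triisopropylbenzenesulfonohydrazide, CC(C)c1cc(C(C)C)c(S(=O)(=O)NN)c(C(C)C)c1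
Why: Acid-catalysed condensation of a ketone with an arenesulfonylhydrazide (sulfonylhydrazone formation) should proceed even beside the quaternary carbon and installs the leaving group for the Shapiro reaction.

Step 2
Reactants: 2 N'-(2,2-dimethylcyclohexylidene)-2,4,6-triisopropylbenzenesulfonohydrazide
Product: 4 6,6-dimethylcyclohex-1-ene-1-carbaldehyde, via vinyllithium 3 (not isolated)
Conditions: n-BuLi (2.2 equiv), THF, −78 → 0 °C; DMF, 0 °C; then H2O
Reagents that add atoms: N,N-dimethylformamide, CN(C)C=O
Why: Shapiro reaction, in which double deprotonation (possible only at the single α-methylene group) is followed by loss of sulfinate and N2 to give the vinyllithium regiospecifically, which DMF then formylates.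

Step 3
Reactants: 4 6,6-dimethylcyclohex-1-ene-1-carbaldehyde
Product: 6 (R)-1-(6,6-dimethylcyclohex-1-en-1-yl)but-3-en-1-ol, via borinate ester 5 (not isolated)
Conditions: (+)-Ipc2B(allyl) (reagent derived from (−)-α-pinene, commercial solution), Et2O, −78 °C; then 3 M NaOH, 30% H2O2, rt
Reagents that add atoms: (+)-B-allyldiisopinocampheylborane, C=CCB([C@H]1C[C@H]2C[C@@H]([C@@H]1C)C2(C)C)[C@H]1C[C@H]2C[C@@H]([C@@H]1C)C2(C)C
Why: Brown asymmetric allylboration through a chair Zimmerman–Traxler transition state, in which this reagent enantiomer should deliver the allyl group to the Re face of the enal (as it does with aryl aldehydes) and so set the (R)-carbinol centre, the future C6, under reagent control.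

Step 4
Reactants: 6 (R)-1-(6,6-dimethylcyclohex-1-en-1-yl)but-3-en-1-ol; 7 acryloyl chloride
Product: 8 (R)-1-(6,6-dimethylcyclohex-1-en-1-yl)but-3-en-1-yl acrylate
Conditions: Et3N, DMAP (cat.), CH2Cl2, 0 °C
Reagents that add atoms: none
Why: DMAP-catalysed esterification of a secondary alcohol with an acid chloride gives the diene for metathesis without touching the carbinol configuration.

Step 5
Reactants: 8 (R)-1-(6,6-dimethylcyclohex-1-en-1-yl)but-3-en-1-yl acrylate
Product: 9 (R)-6-(6,6-dimethylcyclohex-1-en-1-yl)-5,6-dihydro-2H-pyran-2-one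
Conditions: second-generation Grubbs catalyst RuCl2(=CHPh)(PCy3)(H2IMes) (5 mol %), CH2Cl2 (0.01 M), 40 °C
Reagents that add atoms: none
Why: Ring-closing metathesis between the terminal olefin and the acrylate closes the six-membered unsaturated lactone with loss of ethene, while the trisubstituted cyclohexene beside the quaternary carbon should not engage the ruthenium carbene.

Step 6
Reactants: 9 (R)-6-(6,6-dimethylcyclohex-1-en-1-yl)-5,6-dihydro-2H-pyran-2-one
Product: 10 (4S,6R)-6-(6,6-dimethylcyclohex-1-en-1-yl)-4-methyltetrahydro-2H-pyran-2-one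
Conditions: Me2CuLi (from CuI and MeLi, 1:2), Et2O, −78 → −40 °C; then aq. NH4Cl
Reagents that add atoms: lithium dimethylcuprate, [Li+].C[Cu-]C
Why: Gilman cuprate conjugate addition, in which axial attack on the half-chair enoate anti to the pseudo-equatorial C6 substituent should give the 4,6-trans lactone (4S), and at low temperature 1,4-addition should outpace SN2′ opening of the allylic lactone.

Step 7
Reactants: 11 1,2,4,5-tetramethoxybenzene
Product: 13 (2,3,5,6-tetramethoxyphenyl)methanol, via aryllithium 12 (not isolated)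
Conditions: n-BuLi, THF, 0 °C → rt; (CH2O)n, 0 °C → rt; then H2O
Reagents that add atoms: formaldehyde (as paraformaldehyde), C=O
Why: Directed ortho-lithiation at the position flanked by two methoxy groups, followed by addition of the aryllithium to formaldehyde, gives the benzylic alcohol.

Step 8
Reactants: 13 (2,3,5,6-tetramethoxyphenyl)methanol
Product: 14 3-(bromomethyl)-1,2,4,5-tetramethoxybenzene
Conditions: PBr3, Et2O, 0 °C
Reagents that add atoms: phosphorus tribromide, BrP(Br)Br
Why: Conversion of a primary benzylic alcohol into the bromide with PBr3 (SN2 displacement of a phosphite ester) is routine for electron-rich benzyl alcohols.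

Step 9
Reactants: 10 (4S,6R)-6-(6,6-dimethylcyclohex-1-en-1-yl)-4-methyltetrahydro-2H-pyran-2-one; 14 3-(bromomethyl)-1,2,4,5-tetramethoxybenzene
Product: 16 (3R,4S,6R)-6-(6,6-dimethylcyclohex-1-en-1-yl)-4-methyl-3-(2,3,5,6-tetramethoxybenzyl)tetrahydro-2H-pyran-2-one, via lithium enolate 15 (not isolated)
Conditions: LiN(iPr)2 (commercial solution), THF, −78 °C; then 14, DMPU, −78 → −30 °C
Reagents that add atoms: none
Why: C-alkylation of a lactone enolate with a reactive benzylic bromide (SN2), in which the electrophile should enter mainly anti to the C4 methyl group, although the new C3 centre is erased in the next step so that either epimer serves.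

Step 10
Reactants: 16 (3R,4S,6R)-6-(6,6-dimethylcyclohex-1-en-1-yl)-4-methyl-3-(2,3,5,6-tetramethoxybenzyl)tetrahydro-2H-pyran-2-one
Product: 20 (1S,2S,8aR)-2,5,5-trimethyl-1-(2,3,5,6-tetramethoxybenzyl)-1,2,3,5,6,7,8,8a-octahydronaphthalene-1-carboxylic acid, via lithium enolate 17 (not isolated), via silyl ketene acetal 18 (not isolated), via silyl ester 19 (not isolated)
Conditions: LiN(iPr)2 (commercial solution), THF, −78 °C; TBSCl, DMPU, −78 °C → rt; toluene, 110 °C; then AcOH/THF/H2O, rt
Reagents that add atoms: none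
Why: Enolisation and O-silylation give the cyclic silyl ketene acetal 18, whose array (ketene acetal C=C, ring oxygen, carbinol carbon C6, cyclohexenyl C=C) undergoes a concerted, suprafacial [3,3] sigmatropic shift, the Ireland–Claisen rearrangement in its ring-contracting form known for 6-alkenyl lactones, forming C9–C10 while C6–O breaks and C5=C6 appears. Ring B is closed within the pericyclic event itself: the four lactone carbons C9–C8–C7–C6 and the two olefin carbons become the cyclohexene through a boat, bicyclo[2.2.2]octane-like transition state with the cyclohexenyl group axial, the only geometry in which the tethered termini can meet. C10 is set because C9 must bond to the olefin face that carried the lactone oxygen, and C9 is set because the same constraint leaves the carboxyl carbon on that face (trans to H-10) and the arylmethyl group outside the boat (cis to H-10), so both centres derive from the (R)-carbinol carbon C6. The C8 methyl group, trans to the cyclohexenyl group in the lactone, lies on the convex side of the boat and ends cis to the carboxyl carbon. The step needs clean O-silylation of a fully substituted enolate and a single transition-state topology; the ring fixes the ketene acetal geometry, a chair is impossible for the tethered system, and the C3 configuration of 16 disappears on enolisation.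

Step 11
Reactants: 20 (1S,2S,8aR)-2,5,5-trimethyl-1-(2,3,5,6-tetramethoxybenzyl)-1,2,3,5,6,7,8,8a-octahydronaphthalene-1-carboxylic acid
Product: 21 [(1S,2S,8aR)-2,5,5-trimethyl-1-(2,3,5,6-tetramethoxybenzyl)-1,2,3,5,6,7,8,8a-octahydronaphthalen-1-yl]methanol
Conditions: LiAlH4, THF, 65 °C; then H2O, 15% NaOH (Fieser work-up)
Reagents that add atoms: none
Why: Hydride reduction of a carboxylic acid with LiAlH4 gives the neopentyl primary alcohol, and no stereocentre is at risk because C9 is quaternary.

Step 12
Reactants: 21 [(1S,2S,8aR)-2,5,5-trimethyl-1-(2,3,5,6-tetramethoxybenzyl)-1,2,3,5,6,7,8,8a-octahydronaphthalen-1-yl]methanol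
Product: 22 (1S,2S,8aR)-2,5,5-trimethyl-1-(2,3,5,6-tetramethoxybenzyl)-1,2,3,5,6,7,8,8a-octahydronaphthalene-1-carbaldehyde
Conditions: Dess–Martin periodinane, CH2Cl2, rt
Reagents that add atoms: none
Why: Dess–Martin oxidation of a primary alcohol stops at the aldehyde, which cannot enolise or epimerise because its α-carbon is quaternary.

Step 13
Reactants: 22 (1S,2S,8aR)-2,5,5-trimethyl-1-(2,3,5,6-tetramethoxybenzyl)-1,2,3,5,6,7,8,8a-octahydronaphthalene-1-carbaldehyde
Product: 24 3-{[(1R,2S,8aS)-1,2,5,5-tetramethyl-1,2,3,5,6,7,8,8a-octahydronaphthalen-1-yl]methyl}-1,2,4,5-tetramethoxybenzene, via hydrazone 23 (not isolated)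
Conditions: N2H4·H2O, KOH, diethylene glycol, 130 °C, then 200 °C
Reagents that add atoms: none
Why: Wolff–Kishner reduction (Huang-Minlon modification), in which the hydrazone loses N2 under hot base and the resulting carbanion is protonated to the 9-methyl group, under conditions that aryl methyl ethers and an isolated trisubstituted olefin should tolerate.

Step 14
Reactants: 24 3-{[(1R,2S,8aS)-1,2,5,5-tetramethyl-1,2,3,5,6,7,8,8a-octahydronaphthalen-1-yl]methyl}-1,2,4,5-tetramethoxybenzene
Product: 25 2,5-dimethoxy-3-{[(1R,2S,8aS)-1,2,5,5-tetramethyl-1,2,3,5,6,7,8,8a-octahydronaphthalen-1-yl]methyl}cyclohexa-2,5-diene-1,4-dione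
Conditions: (NH4)2Ce(NO3)6, MeCN/H2O, 0 °C
Reagents that add atoms: water, O
Why: Oxidative demethylation of a para-dimethoxyarene by tetravalent cerium, in which the symmetry of the aryl ring about its benzylic axis makes either para pair give the same 2,5-dimethoxy-1,4-benzoquinone, and the electron-rich arene should be oxidised in preference to the isolated olefin.

Step 15
Reactants: 25 2,5-dimethoxy-3-{[(1R,2S,8aS)-1,2,5,5-tetramethyl-1,2,3,5,6,7,8,8a-octahydronaphthalen-1-yl]methyl}cyclohexa-2,5-diene-1,4-dione
Product: 26 2-hydroxy-5-methoxy-3-{[(1R,2S,8aS)-1,2,5,5-tetramethyl-1,2,3,5,6,7,8,8a-octahydronaphthalen-1-yl]methyl}cyclohexa-2,5-diene-1,4-dione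
Conditions: KOH, MeOH/H2O, rt; then 1 M HCl
Reagents that add atoms: potassium hydroxide, [K+].[OH-]
Why: Addition–elimination of hydroxide at a vinylogous ester, in which the C2 methoxy group, wedged between a carbonyl and the side chain and twisted out of conjugation, is expected to be the more labile one, and the hydroxyquinone anion formed should resist a second hydrolysis.

Step 16
Reactants: 26 2-hydroxy-5-methoxy-3-{[(1R,2S,8aS)-1,2,5,5-tetramethyl-1,2,3,5,6,7,8,8a-octahydronaphthalen-1-yl]methyl}cyclohexa-2,5-diene-1,4-dione; 27 isopentylamine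
Product: 28 nakijiquinone M
Conditions: 27 (3 equiv), EtOH, rt
Reagents that add atoms: none
Why: Addition–elimination of the primary amine at the remaining methoxy-bearing carbon (exchange of a vinylogous ester for a vinylogous amide), the hydroxyl-bearing carbon being shielded as its enolate salt under the basic conditions.

**Compound list**

1 | 2,2-dimethylcyclohexanone | CC1(C)CCCCC1=O | starting material
2 | N'-(2,2-dimethylcyclohexylidene)-2,4,6-triisopropylbenzenesulfonohydrazide | CC1(C)CCCCC1=NNS(=O)(=O)c1c(C(C)C)cc(C(C)C)cc1C(C)C | intermediate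
3 | (6,6-dimethylcyclohex-1-en-1-yl)lithium | [Li]C1=CCCCC1(C)C | intermediate (not isolated)
4 | 6,6-dimethylcyclohex-1-ene-1-carbaldehyde | O=CC1=CCCCC1(C)C | intermediate
5 | (R)-1-(6,6-dimethylcyclohex-1-en-1-yl)but-3-en-1-yl diisopinocampheylborinate | C=CC[C@@H](OB([C@H]1C[C@H]2C[C@@H]([C@@H]1C)C2(C)C)[C@H]1C[C@H]2C[C@@H]([C@@H]1C)C2(C)C)C1=CCCCC1(C)C | intermediate (not isolated)
6 | (R)-1-(6,6-dimethylcyclohex-1-en-1-yl)but-3-en-1-ol | C=CC[C@@H](O)C1=CCCCC1(C)C | intermediate
7 | acryloyl chloride | C=CC(=O)Cl | starting material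
8 | (R)-1-(6,6-dimethylcyclohex-1-en-1-yl)but-3-en-1-yl acrylate | C=CC[C@@H](OC(=O)C=C)C1=CCCCC1(C)C | intermediate
9 | (R)-6-(6,6-dimethylcyclohex-1-en-1-yl)-5,6-dihydro-2H-pyran-2-one | O=C1C=CC[C@H](C2=CCCCC2(C)C)O1 | intermediate
10 | (4S,6R)-6-(6,6-dimethylcyclohex-1-en-1-yl)-4-methyltetrahydro-2H-pyran-2-one (4,6-trans) | O=C1C[C@@H](C)C[C@H](C2=CCCCC2(C)C)O1 | intermediate
11 | 1,2,4,5-tetramethoxybenzene | COc1cc(OC)c(OC)cc1OC | starting material
12 | (2,3,5,6-tetramethoxyphenyl)lithium | [Li]c1c(OC)c(OC)cc(OC)c1OC | intermediate (not isolated)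
13 | (2,3,5,6-tetramethoxyphenyl)methanol | COc1cc(OC)c(OC)c(CO)c1OC | intermediate
14 | 3-(bromomethyl)-1,2,4,5-tetramethoxybenzene | COc1cc(OC)c(OC)c(CBr)c1OC | intermediate
15 | lithium (4S,6R)-6-(6,6-dimethylcyclohex-1-en-1-yl)-4-methyl-5,6-dihydro-4H-pyran-2-olate | [Li]OC1=C[C@@H](C)C[C@H](C2=CCCCC2(C)C)O1 | intermediate (not isolated)
16 | (3R,4S,6R)-6-(6,6-dimethylcyclohex-1-en-1-yl)-4-methyl-3-(2,3,5,6-tetramethoxybenzyl)tetrahydro-2H-pyran-2-one | COc1cc(OC)c(OC)c(C[C@H]2C(=O)O[C@@H](C3=CCCCC3(C)C)C[C@@H]2C)c1OC | intermediate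
17 | lithium (4S,6R)-6-(6,6-dimethylcyclohex-1-en-1-yl)-4-methyl-3-(2,3,5,6-tetramethoxybenzyl)-5,6-dihydro-4H-pyran-2-olate | COc1cc(OC)c(OC)c(CC2=C(O[Li])O[C@@H](C3=CCCCC3(C)C)C[C@@H]2C)c1OC | intermediate (not isolated)
18 | tert-butyl{[(4S,6R)-6-(6,6-dimethylcyclohex-1-en-1-yl)-4-methyl-3-(2,3,5,6-tetramethoxybenzyl)-5,6-dihydro-4H-pyran-2-yl]oxy}dimethylsilane | COc1cc(OC)c(OC)c(CC2=C(O[Si](C)(C)C(C)(C)C)O[C@@H](C3=CCCCC3(C)C)C[C@@H]2C)c1OC | intermediate (not isolated)
19 | tert-butyldimethylsilyl (1S,2S,8aR)-2,5,5-trimethyl-1-(2,3,5,6-tetramethoxybenzyl)-1,2,3,5,6,7,8,8a-octahydronaphthalene-1-carboxylate | COc1cc(OC)c(OC)c(C[C@@]2(C(=O)O[Si](C)(C)C(C)(C)C)[C@@H]3CCCC(C)(C)C3=CC[C@@H]2C)c1OC | intermediate (not isolated)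
20 | (1S,2S,8aR)-2,5,5-trimethyl-1-(2,3,5,6-tetramethoxybenzyl)-1,2,3,5,6,7,8,8a-octahydronaphthalene-1-carboxylic acid (carboxyl on C9, trans to H-10, cis to the C8 methyl) | COc1cc(OC)c(OC)c(C[C@@]2(C(=O)O)[C@@H]3CCCC(C)(C)C3=CC[C@@H]2C)c1OC | intermediate
21 | [(1S,2S,8aR)-2,5,5-trimethyl-1-(2,3,5,6-tetramethoxybenzyl)-1,2,3,5,6,7,8,8a-octahydronaphthalen-1-yl]methanol | COc1cc(OC)c(OC)c(C[C@@]2(CO)[C@@H]3CCCC(C)(C)C3=CC[C@@H]2C)c1OC | intermediate
22 | (1S,2S,8aR)-2,5,5-trimethyl-1-(2,3,5,6-tetramethoxybenzyl)-1,2,3,5,6,7,8,8a-octahydronaphthalene-1-carbaldehyde | COc1cc(OC)c(OC)c(C[C@@]2(C=O)[C@@H]3CCCC(C)(C)C3=CC[C@@H]2C)c1OC | intermediate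
23 | hydrazone of aldehyde 22 | COc1cc(OC)c(OC)c(C[C@@]2(C=NN)[C@@H]3CCCC(C)(C)C3=CC[C@@H]2C)c1OC | intermediate (not isolated)
24 | 3-{[(1R,2S,8aS)-1,2,5,5-tetramethyl-1,2,3,5,6,7,8,8a-octahydronaphthalen-1-yl]methyl}-1,2,4,5-tetramethoxybenzene | COc1cc(OC)c(OC)c(C[C@@]2(C)[C@@H]3CCCC(C)(C)C3=CC[C@@H]2C)c1OC | intermediate
25 | 2,5-dimethoxy-3-{[(1R,2S,8aS)-1,2,5,5-tetramethyl-1,2,3,5,6,7,8,8a-octahydronaphthalen-1-yl]methyl}cyclohexa-2,5-diene-1,4-dione | COC1=CC(=O)C(OC)=C(C[C@@]2(C)[C@@H]3CCCC(C)(C)C3=CC[C@@H]2C)C1=O | intermediate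
26 | 2-hydroxy-5-methoxy-3-{[(1R,2S,8aS)-1,2,5,5-tetramethyl-1,2,3,5,6,7,8,8a-octahydronaphthalen-1-yl]methyl}cyclohexa-2,5-diene-1,4-dione | COC1=CC(=O)C(O)=C(C[C@@]2(C)[C@@H]3CCCC(C)(C)C3=CC[C@@H]2C)C1=O | intermediate
27 | isopentylamine (3-methylbutan-1-amine) | CC(C)CCN | starting material
28 | nakijiquinone M, 2-hydroxy-5-[(3-methylbutyl)amino]-3-{[(1R,2S,8aS)-1,2,5,5-tetramethyl-1,2,3,5,6,7,8,8a-octahydronaphthalen-1-yl]methyl}cyclohexa-2,5-diene-1,4-dione | CC(C)CCNC1=CC(=O)C(O)=C(C[C@@]2(C)[C@@H]3CCCC(C)(C)C3=CC[C@@H]2C)C1=O | target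

**Step count**

Total: 16 steps. Longest linear sequence: 14 steps (steps 1–6 and 9–16); steps 7 and 8 make the benzylic bromide in a side branch.

**Steps most likely to fail**

Step 10. The fully substituted α-carbon of 16 may enolise or O-silylate sluggishly, and the crowded bond between a tetrasubstituted ketene acetal carbon and a ring CH may form so slowly that the ketene acetal decomposes on heating. The fallback sets out from 10 and comes back at 20, moving the ring contraction ahead of the benzylation so that the shift joins two less substituted carbons. Lactone 10 is enolised to 15 and silylated with TBSCl to the silyl ketene acetal F1. Heating in toluene should give the silyl ester F2 through the same boat, and AcOH/THF/H2O frees the secondary acid F3. LiN(iPr)2 (2.2 equiv) converts F3 into the dilithium dianion F4, which is alkylated with bromide 14. The electrophile should enter equatorially, on the face of H-8 and H-10 and anti to the C8 methyl group and the C1 methylene, to give acid 20.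

Step 13. Hydrazone formation at the neopentyl aldehyde may stay incomplete, or hot KOH may cleave aryl methyl ethers. The fallback sets out from 21 and comes back at 24, replacing the ionic reduction by a radical deoxygenation (Barton–McCombie). Alcohol 21 is converted with NaH, CS2 and MeI in THF into the S-methyl xanthate F5, which is reduced with Bu3SnH and AIBN in toluene at 110 °C. The primary radical at the C9 branch has no favourable cyclisation or aryl-shift pathway and should simply abstract hydrogen to give 24.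

Step 15. Hydroxide may attack the less hindered methoxy-bearing carbon C5 instead of C2, giving poor regioselectivity. The fallback sets out from 25 and comes back at 28, inverting the order of the last two operations so that a preference for the unhindered position works in favour of the target. Dimethoxyquinone 25 is treated with isopentylamine 27 in EtOH, which should displace the C5 methoxy group and give the aminomethoxyquinone F6. The one remaining methoxy group, at C2, is then hydrolysed with KOH in MeOH/H2O and the mixture acidified to give 28.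

**Further compounds**

F1 | step 10 | tert-butyl{[(4S,6R)-6-(6,6-dimethylcyclohex-1-en-1-yl)-4-methyl-5,6-dihydro-4H-pyran-2-yl]oxy}dimethylsilane | CC(C)(C)[Si](C)(C)OC1=C[C@@H](C)C[C@H](C2=CCCCC2(C)C)O1
F2 | step 10 | tert-butyldimethylsilyl (1S,2S,8aS)-2,5,5-trimethyl-1,2,3,5,6,7,8,8a-octahydronaphthalene-1-carboxylate | CC(C)(C)[Si](C)(C)OC(=O)[C@@H]1[C@@H]2CCCC(C)(C)C2=CC[C@@H]1C
F3 | step 10 | (1S,2S,8aS)-2,5,5-trimethyl-1,2,3,5,6,7,8,8a-octahydronaphthalene-1-carboxylic acid | OC(=O)[C@@H]1[C@@H]2CCCC(C)(C)C2=CC[C@@H]1C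
F4 | step 10 | dilithium dianion (ene-diolate) of acid F3 | [Li]OC(O[Li])=C1[C@@H]2CCCC(C)(C)C2=CC[C@@H]1C
F5 | step 13 | O-{[(1S,2S,8aR)-2,5,5-trimethyl-1-(2,3,5,6-tetramethoxybenzyl)-1,2,3,5,6,7,8,8a-octahydronaphthalen-1-yl]methyl} S-methyl carbonodithioate | COc1cc(OC)c(OC)c(C[C@@]2(COC(=S)SC)[C@@H]3CCCC(C)(C)C3=CC[C@@H]2C)c1OC
F6 | step 15 | 2-methoxy-5-[(3-methylbutyl)amino]-3-{[(1R,2S,8aS)-1,2,5,5-tetramethyl-1,2,3,5,6,7,8,8a-octahydronaphthalen-1-yl]methyl}cyclohexa-2,5-diene-1,4-dione | CC(C)CCNC1=CC(=O)C(OC)=C(C[C@@]2(C)[C@@H]3CCCC(C)(C)C3=CC[C@@H]2C)C1=O
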